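**Plan**

- Retrosynthesis: the four aryl methyl ethers are cut last. The isoflavone pyranone is then opened at C4–C4a, C2–C3 and O1–C2, leaving phloroglucinol, a flavonyl-substituted arylacetic acid and one formyl carbon. Finally the biaryl bond between C3' of isoflavone ring B and C8 of the flavone is cut to an 8-iodoflavone and an arylboronate.
- Forward: the flavone is bought as its trimethyl ether and iodinated at C8; the bromo acid is esterified and borylated; a Suzuki coupling joins the halves and saponification frees the acid.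
- The only ring built is the isoflavone pyranone (O1, C2, C3, C4, C4a, C8a), closed in one flask on unprotected phloroglucinol; global demethylation ends the route.
- Enabling feature: isoflavone ring A (C4a, C5, C6, C7, C8, C8a, with oxygen on C5, C7 and C8a) is a phloroglucinol nucleus. It is threefold symmetric, so C4 and C3 can come from the arylacetic acid and C2 from DMF without protection or a regiochemical choice.
- Stereochemistry: none has to be set; the target has no stereocentre.

Key step: step 6

Remark: the biaryl axis carries no descriptor in the target and is treated as configurationally mobile; phloroglucinol is used anhydrous (the commercial dihydrate is dried first).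

**Route**

Step 1
Reactants: 1 5,7,4'-trimethoxyflavone (apigenin trimethyl ether)
Product: 2 8-iodo-5,7,4'-trimethoxyflavone
Conditions: I2, AgOCOCF3, CH2Cl2, 0 °C to rt, dark
Reagents that add atoms: iodine, II
Why: Electrophilic aromatic iodination should go to C8, which is para to the 5-methoxy group, ortho to the 7-methoxy group and O1, and less crowded than C6 between two methoxy groups, as is usual for 5-O-alkylated 5,7-dioxygenated flavones; ring B is deactivated by conjugation with the pyranone.

Step 2
Reactants: 3 3-bromo-4-methoxyphenylacetic acid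
Product: 4 methyl 2-(3-bromo-4-methoxyphenyl)acetate
Conditions: MeOH, H2SO4 (cat.), reflux
Reagents that add atoms: methanol, CO
Why: Fischer esterification masks the carboxylic acid so that it cannot interfere with the two palladium-mediated steps that follow.

Step 3
Reactants: 4 methyl 2-(3-bromo-4-methoxyphenyl)acetate
Product: 5 methyl 2-[4-methoxy-3-(4,4,5,5-tetramethyl-1,3,2-dioxaborolan-2-yl)phenyl]acetate
Conditions: B2pin2, PdCl2(dppf) (3 mol %), KOAc, 1,4-dioxane, 90 °C
Reagents that add atoms: bis(pinacolato)diboron, CC1(C)OB(OC1(C)C)B1OC(C)(C)C(C)(C)O1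
Why: Miyaura borylation of an aryl bromide tolerates the ortho-methoxy group, and KOAc is too weak a base to enolise the arylacetate or to trigger homocoupling of the boronate with unreacted bromide.

Step 4
Reactants: 2 8-iodo-5,7,4'-trimethoxyflavone; 5 methyl 2-[4-methoxy-3-(4,4,5,5-tetramethyl-1,3,2-dioxaborolan-2-yl)phenyl]acetate
Product: 6 methyl 2-[3-(5,7-dimethoxy-2-(4-methoxyphenyl)-4-oxochromen-8-yl)-4-methoxyphenyl]acetate
Conditions: Pd(OAc)2 (5 mol %), SPhos (10 mol %), K3PO4, toluene/H2O, 90 °C
Reagents that add atoms: none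
Why: Suzuki–Miyaura coupling should work because the aryl iodide adds readily to zerovalent palladium and the bulky, electron-rich SPhos ligand is established for biaryls with three ortho substituents; partial ester hydrolysis by the base would be harmless because step 5 follows.

Step 5
Reactants: 6 methyl 2-[3-(5,7-dimethoxy-2-(4-methoxyphenyl)-4-oxochromen-8-yl)-4-methoxyphenyl]acetate
Product: 7 2-[3-(5,7-dimethoxy-2-(4-methoxyphenyl)-4-oxochromen-8-yl)-4-methoxyphenyl]acetic acid
Conditions: LiOH, THF/MeOH/H2O, rt; then 1 M HCl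
Reagents that add atoms: lithium hydroxide, [Li+].[OH-]
Why: Saponification of the unhindered methyl ester proceeds at room temperature, where the 2-arylchromone resists hydroxide (ring opening needs hot concentrated alkali).

Step 6
Reactants: 7 2-[3-(5,7-dimethoxy-2-(4-methoxyphenyl)-4-oxochromen-8-yl)-4-methoxyphenyl]acetic acid; 8 phloroglucinol
Product: 10 3-[3-(5,7-dimethoxy-2-(4-methoxyphenyl)-4-oxochromen-8-yl)-4-methoxyphenyl]-5,7-dihydroxychromen-4-one, via deoxybenzoin 9 (not isolated)
Conditions: BF3·Et2O (solvent), 80 °C; then DMF, MeSO2Cl, 70 °C; aq. NaOAc work-up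
Reagents that add atoms: N,N-dimethylformamide, CN(C)C=O
Why: In BF3·Et2O the acid is activated as a boron mixed anhydride and acylates a ring carbon of 8 (Friedel–Crafts C-acylation, forming C4–C4a), the ketone 9 being held as its O,O-difluoroboron chelate; DMF and MeSO2Cl then give a Vilsmeier-type iminium salt that formylates the enolised benzylic methylene (C2–C3), and the neighbouring phenolic oxygen adds to the iminium carbon (O1–C2) before dimethylamine is lost. The closest known reaction type is the one-flask isoflavone synthesis from phenols and arylacetic acids in BF3·Et2O with DMF and MeSO2Cl, which is established for phloroglucinol and for substrates with free hydroxyl groups. The single ring formed, the pyranone, closes in the 6-exo-trig mode at the exocyclic C=N+ bond and becomes aromatic by elimination. No stereocentre is created. The step needs mono-C-acylation and formylation at the methylene only: the threefold symmetry of 8 makes all ring carbons and, afterwards, both ortho-hydroxyls equivalent, the first acyl group and the boron chelate deactivate ring A toward a second acylation or ring formylation, and the methylene between chelated carbonyl and aryl is the most nucleophilic carbon once enolised. The flavone half, with its carbonyl tied up by BF3, is expected to be a spectator; should hot BF3·Et2O remove part of its 5-methyl group, that material converges on 11 in step 7.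

Step 7
Reactants: 10 3-[3-(5,7-dimethoxy-2-(4-methoxyphenyl)-4-oxochromen-8-yl)-4-methoxyphenyl]-5,7-dihydroxychromen-4-one
Product: 11 3-[3-(5,7-dihydroxy-2-(4-hydroxyphenyl)-4-oxochromen-8-yl)-4-hydroxyphenyl]-5,7-dihydroxychromen-4-one (target)
Conditions: BBr3 (excess), CH2Cl2, −78 °C to rt; then ice-water
Reagents that add atoms: none
Why: Lewis-acid ether cleavage (boron coordinates each ether oxygen, bromide attacks the methyl group in an SN2 step) should remove all four methyl groups, the 5-methoxy group peri to the carbonyl going first, while the low temperature and absence of hot protic acid avoid ring-opening and reclosure (Wessely–Moser isomerisation) of the 8-aryl-5,7-dihydroxyflavone.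

**Compound list**

1 | 5,7,4'-trimethoxyflavone (5,7-dimethoxy-2-(4-methoxyphenyl)chromen-4-one) | COc1ccc(cc1)-c1cc(=O)c2c(OC)cc(OC)cc2o1 | starting material
2 | 8-iodo-5,7,4'-trimethoxyflavone | COc1ccc(cc1)-c1cc(=O)c2c(OC)cc(OC)c(I)c2o1 | intermediate
3 | 3-bromo-4-methoxyphenylacetic acid | COc1ccc(CC(=O)O)cc1Br | starting material
4 | methyl 2-(3-bromo-4-methoxyphenyl)acetate | COC(=O)Cc1ccc(OC)c(Br)c1 | intermediate
5 | methyl 2-[4-methoxy-3-(4,4,5,5-tetramethyl-1,3,2-dioxaborolan-2-yl)phenyl]acetate | COC(=O)Cc1ccc(OC)c(c1)B1OC(C)(C)C(C)(C)O1 | intermediate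
6 | methyl 2-[3-(5,7-dimethoxy-2-(4-methoxyphenyl)-4-oxochromen-8-yl)-4-methoxyphenyl]acetate | COC(=O)Cc1ccc(OC)c(c1)-c1c(OC)cc(OC)c2c(=O)cc(-c3ccc(OC)cc3)oc12 | intermediate
7 | 2-[3-(5,7-dimethoxy-2-(4-methoxyphenyl)-4-oxochromen-8-yl)-4-methoxyphenyl]acetic acid | COc1ccc(CC(=O)O)cc1-c1c(OC)cc(OC)c2c(=O)cc(-c3ccc(OC)cc3)oc12 | intermediate
8 | phloroglucinol (benzene-1,3,5-triol) | Oc1cc(O)cc(O)c1 | starting material
9 | deoxybenzoin, 2-[3-(5,7-dimethoxy-2-(4-methoxyphenyl)-4-oxochromen-8-yl)-4-methoxyphenyl]-1-(2,4,6-trihydroxyphenyl)ethanone (present in the flask as its difluoroboron chelate) | O=C(Cc1ccc(OC)c(c1)-c1c(OC)cc(OC)c2c(=O)cc(-c3ccc(OC)cc3)oc12)c1c(O)cc(O)cc1O | intermediate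
10 | 3-[3-(5,7-dimethoxy-2-(4-methoxyphenyl)-4-oxochromen-8-yl)-4-methoxyphenyl]-5,7-dihydroxychromen-4-one | O=c1c(-c2ccc(OC)c(-c3c(OC)cc(OC)c4c(=O)cc(-c5ccc(OC)cc5)oc34)c2)coc2cc(O)cc(O)c12 | intermediate
11 | 3-[3-(5,7-dihydroxy-2-(4-hydroxyphenyl)-4-oxochromen-8-yl)-4-hydroxyphenyl]-5,7-dihydroxychromen-4-one | O=c1c(-c2ccc(O)c(-c3c(O)cc(O)c4c(=O)cc(-c5ccc(O)cc5)oc34)c2)coc2cc(O)cc(O)c12 | target

**Count**

Total steps: 7. Longest linear sequence: 6 steps (steps 2, 3, 4, 5, 6 and 7, from acid 3).

**Steps most likely to fail**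

Step 6. The Friedel–Crafts stage may stall, or drift to O-acylation and multiple acylation, because the large acid is sluggish and poorly soluble in BF3·Et2O; prolonged heating would also erode the flavone 5-methyl ether. The fallback builds the ketone by a Hoesch reaction instead. It sets out from ester 6: ammonolysis (NH3, MeOH, sealed tube, 50 °C) would give the primary amide 2-[3-(5,7-dimethoxy-2-(4-methoxyphenyl)-4-oxochromen-8-yl)-4-methoxyphenyl]acetamide F1. Dehydration ((CF3CO)2O, pyridine, CH2Cl2, 0 °C) would give the nitrile 2-[3-(5,7-dimethoxy-2-(4-methoxyphenyl)-4-oxochromen-8-yl)-4-methoxyphenyl]acetonitrile F2. Hoesch condensation of this nitrile with phloroglucinol 8 (ZnCl2, dry HCl, Et2O–dioxane, 0 °C) should deliver the ketiminium chloride F3, and hydrolysis in hot water then gives the deoxybenzoin 9, now isolated. Closure of 9 with DMF, BF3·Et2O and MeSO2Cl at 70 °C returns to the route at 10.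

Step 4. Transmetalation at the doubly ortho-flanked C8 may be slow, so that protodeboronation of the ortho-methoxy boronate 5 and hydrodeiodination of 2 outrun the coupling. The fallback exchanges the roles of the partners, the arrangement known for biflavone ethers joined in this 3',8 manner. It sets out from iodide 2: Miyaura borylation (B2pin2, PdCl2(dppf), KOAc, DMSO, 80 °C) would give the flavone boronate 5,7-dimethoxy-2-(4-methoxyphenyl)-8-(4,4,5,5-tetramethyl-1,3,2-dioxaborolan-2-yl)chromen-4-one F4. Coupling of this boronate with the unhindered bromide 4 (Pd(PPh3)4, Na2CO3, DME/H2O, 85 °C) returns to the route at 6.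

Step 7. Cleavage may stop at partly methylated stages, and the long exposure to excess BBr3 and HBr needed for the 7- and 4'-methoxy groups may degrade the isoflavone pyranone. The fallback moves the deprotection ahead of the ring construction. It sets out from acid 7, which contains only the robust flavone: BBr3 in CH2Cl2 would give the tetrahydroxy acid 2-[3-(5,7-dihydroxy-2-(4-hydroxyphenyl)-4-oxochromen-8-yl)-4-hydroxyphenyl]acetic acid F5. This acid and phloroglucinol 8 are then taken through the same one-flask sequence (BF3·Et2O, 80 °C; then DMF, MeSO2Cl, 70 °C), which is known to tolerate free phenols on the arylacetic acid. It would pass through the deoxybenzoin 2-[3-(5,7-dihydroxy-2-(4-hydroxyphenyl)-4-oxochromen-8-yl)-4-hydroxyphenyl]-1-(2,4,6-trihydroxyphenyl)ethanone F6 and close directly to the target 11.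

**Further compounds**

F1 | step 6 | 2-[3-(5,7-dimethoxy-2-(4-methoxyphenyl)-4-oxochromen-8-yl)-4-methoxyphenyl]acetamide | NC(=O)Cc1ccc(OC)c(c1)-c1c(OC)cc(OC)c2c(=O)cc(-c3ccc(OC)cc3)oc12
F2 | step 6 | 2-[3-(5,7-dimethoxy-2-(4-methoxyphenyl)-4-oxochromen-8-yl)-4-methoxyphenyl]acetonitrile | N#CCc1ccc(OC)c(c1)-c1c(OC)cc(OC)c2c(=O)cc(-c3ccc(OC)cc3)oc12
F3 | step 6 | ketiminium chloride, 2-[3-(5,7-dimethoxy-2-(4-methoxyphenyl)-4-oxochromen-8-yl)-4-methoxyphenyl]-1-(2,4,6-trihydroxyphenyl)ethaniminium chloride | [NH2+]=C(Cc1ccc(OC)c(c1)-c1c(OC)cc(OC)c2c(=O)cc(-c3ccc(OC)cc3)oc12)c1c(O)cc(O)cc1O.[Cl-]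
F4 | step 4 | 5,7-dimethoxy-2-(4-methoxyphenyl)-8-(4,4,5,5-tetramethyl-1,3,2-dioxaborolan-2-yl)chromen-4-one | COc1ccc(cc1)-c1cc(=O)c2c(OC)cc(OC)c(B3OC(C)(C)C(C)(C)O3)c2o1
F5 | step 7 | 2-[3-(5,7-dihydroxy-2-(4-hydroxyphenyl)-4-oxochromen-8-yl)-4-hydroxyphenyl]acetic acid | OC(=O)Cc1ccc(O)c(c1)-c1c(O)cc(O)c2c(=O)cc(-c3ccc(O)cc3)oc12
F6 | step 7 | 2-[3-(5,7-dihydroxy-2-(4-hydroxyphenyl)-4-oxochromen-8-yl)-4-hydroxyphenyl]-1-(2,4,6-trihydroxyphenyl)ethanone | O=C(Cc1ccc(O)c(c1)-c1c(O)cc(O)c2c(=O)cc(-c3ccc(O)cc3)oc12)c1c(O)cc(O)cc1O
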